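**Retrosynthetic overview**

1. Target ⇐ one-pot fluoride deprotection of a bis(2-trimethylsilylethyl) ester / bis-TBS ether; the oxirane (the only ring) is formed last but one by reagent-controlled epoxidation of C4=C5 of a (2E,4Z)-dienoate.
2. Dienoate ⇐ key C5–C6 bond by Pd-catalysed Negishi sp3–sp2 coupling of a C6–C14 alkylzinc with a C1–C5 (2E,4Z)-5-iodo-dienoate.
3. Iodo-dienoate ⇐ propyne (Pt-catalysed cis-diboration) + (E)-enol triflate of an acetoacetate (site-selective Suzuki coupling, then B to I with retention).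
4. C6–C14 bromide ⇐ C12–C13 bond and both stereocentres by a copper-catalysed borylative syn-aldol of an acrylate with a C6–C12 bromo aldehyde, then C–B oxidation and silylation.
5. Bromo aldehyde ⇐ (S)-3-bromo-2-methylpropan-1-ol (C7 from the chiral pool) + pent-4-enyl Grignard (Cu-catalysed C8–C9 coupling), then ozonolysis.

Assumption: the SMILES is read as (2E,4S,5R,7S,12S,13R), i.e. C3 and C6 cis on the oxirane and a syn C12-OH/C13-CH2OH pair; positions are numbered along the tetradec-2-enedioic acid chain (C1 = enoic acid carbon).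

**Route**

Step 1
Reactants: 1 (S)-3-bromo-2-methylpropan-1-ol
Product: 2 (S)-3-bromo-2-methylpropyl trifluoromethanesulfonate
Conditions: Tf2O, 2,6-lutidine, CH2Cl2, −78 to −30 °C (cold aqueous work-up, used at once)
Reagents that add atoms: trifluoromethanesulfonic anhydride, O=S(=O)(OS(=O)(=O)C(F)(F)F)C(F)(F)F
Why: O-sulfonylation of a primary alcohol with a hindered pyridine base at low temperature gives the primary triflate without touching the stereocentre (the future C7).

Step 2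
Reactants: 2 (S)-3-bromo-2-methylpropyl trifluoromethanesulfonate; 3 5-bromopent-1-ene
Product: 5 (S)-8-bromo-7-methyloct-1-ene, via pent-4-en-1-ylmagnesium bromide 4 (not isolated)
Conditions: 3, Mg, THF, 40 °C; then 2, Li2CuCl4 (3 mol%), THF, −78 to −20 °C
Reagents that add atoms: none
Why: Copper-catalysed sp3–sp3 Grignard cross-coupling (Kochi type) is far faster at a primary triflate than at a primary bromide at −78 °C, so only C–OTf is replaced (C8–C9 bond) and the C7 configuration from 1 is carried through unchanged.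

Step 3
Reactants: 5 (S)-8-bromo-7-methyloct-1-ene
Product: 7 (S)-7-bromo-6-methylheptanal, via secondary ozonide 6 (not isolated)
Conditions: O3, CH2Cl2, −78 °C; then PPh3, −78 °C to rt
Reagents that add atoms: ozone, [O-][O+]=O
Why: Ozonolysis of the terminal alkene with reductive phosphine work-up gives the C12 aldehyde, and the primary alkyl bromide and the remote stereocentre are inert.

Step 4
Reactants: 8 acryloyl chloride
Product: 9 2-(trimethylsilyl)ethyl prop-2-enoate
Conditions: Me3SiCH2CH2OH, Et3N, CH2Cl2, 0 °C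
Reagents that add atoms: 2-(trimethylsilyl)ethanol, C[Si](C)(C)CCO
Why: Simple esterification of an acid chloride installs the fluoride-labile ester that is kept to the last step.

Step 5
Reactants: 7 (S)-7-bromo-6-methylheptanal; 9 2-(trimethylsilyl)ethyl prop-2-enoate
Product: 11 2-(trimethylsilyl)ethyl (2R,3S,8S)-9-bromo-3-hydroxy-2-(hydroxymethyl)-8-methylnonanoate, via bis-boryl aldol adduct 10 (not isolated)
Conditions: B2pin2 (1.1 equiv), CuCl (5 mol%), NaOt-Bu (8 mol%), 5,5'-bis[bis(3,5-di-tert-butyl-4-methoxyphenyl)phosphino]-4,4'-bi-1,3-benzodioxole [DTBM-SEGPHOS, 6 mol%, used as whichever enantiomer delivers (2R,3S,8S)-11], 9 (1.5 equiv), THF, −40 °C, 7 added over 2 h; then NaBO3·4H2O, THF/H2O, 0 °C to rt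
Reagents that add atoms: sodium perborate, [Na+].[O-]OB=O
Why: Proposed new method: a chiral bisphosphine–copper boryl (monovalent copper, from CuOt-Bu and B2pin2) adds boron to the β-carbon of acrylate 9 to give a (Z)-O-copper enolate, which adds to aldehyde 7 through a closed six-membered chair transition state (syn, so C12 and C13 are set together, with the enantioface fixed by the ligand); B2pin2 then turns the copper aldolate over to 10 by σ-bond metathesis and perborate converts C–B into the C13 hydroxymethyl group with the ester untouched; the closest known reaction types are the copper hydride-catalysed enantioselective syn-reductive aldol of acrylates with aldehydes and the copper-catalysed β-borylation and intramolecular borylative aldol cyclisation of enoates.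

Step 6
Reactants: 11 2-(trimethylsilyl)ethyl (2R,3S,8S)-9-bromo-3-hydroxy-2-(hydroxymethyl)-8-methylnonanoate
Product: 12 2-(trimethylsilyl)ethyl (2R,3S,8S)-9-bromo-3-[(tert-butyldimethylsilyl)oxy]-2-{[(tert-butyldimethylsilyl)oxy]methyl}-8-methylnonanoate
Conditions: TBSOTf (2.5 equiv), 2,6-lutidine, CH2Cl2, −78 to 0 °C
Reagents that add atoms: tert-butyldimethylsilyl trifluoromethanesulfonate, CC(C)(C)[Si](C)(C)OS(=O)(=O)C(F)(F)F
Why: Silyl triflate/lutidine silylation protects both hydroxyls under non-basic conditions, so retro-aldol and epimerisation at C13 are avoided.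

Step 7
Reactants: 13 methyl 3-oxobutanoate
Product: 14 2-(trimethylsilyl)ethyl 3-oxobutanoate
Conditions: Me3SiCH2CH2OH (1.2 equiv), 4-(dimethylamino)pyridine (10 mol%), toluene, reflux with removal of MeOH
Reagents that add atoms: 2-(trimethylsilyl)ethanol, C[Si](C)(C)CCO
Why: β-Keto esters transesterify readily on heating (via the acyl ketene or the DMAP adduct), and removal of methanol drives the exchange.

Step 8
Reactants: 14 2-(trimethylsilyl)ethyl 3-oxobutanoate
Product: 15 2-(trimethylsilyl)ethyl (2E)-3-{[(trifluoromethyl)sulfonyl]oxy}but-2-enoate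
Conditions: Tf2O, aq. Me4NOH (25%), toluene, 5 °C
Reagents that add atoms: trifluoromethanesulfonic anhydride, O=S(=O)(OS(=O)(=O)C(F)(F)F)C(F)(F)F
Why: Stereoselective enol triflation: the non-chelated tetramethylammonium enolate is triflated to the (E)-enol triflate (OTf trans to the ester), which fixes the later 2E geometry.

Step 9
Reactants: 16 propyne
Product: 17 (E)-1,2-bis(4,4,5,5-tetramethyl-1,3,2-dioxaborolan-2-yl)prop-1-ene (the two boryl groups cis)
Conditions: B2pin2, Pt(PPh3)4 (3 mol%), DMF, 80 °C, sealed vessel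
Reagents that add atoms: bis(pinacolato)diboron, CC1(C)OB(OC1(C)C)B1OC(C)(C)C(C)(C)O1
Why: Platinum-catalysed diboration of an alkyne is a strict syn addition, which places the two boron atoms cis and thereby encodes the later C3/C6 cis relation of the 4Z olefin.

Step 10
Reactants: 15 2-(trimethylsilyl)ethyl (2E)-3-{[(trifluoromethyl)sulfonyl]oxy}but-2-enoate; 17 (E)-1,2-bis(4,4,5,5-tetramethyl-1,3,2-dioxaborolan-2-yl)prop-1-ene
Product: 18 2-(trimethylsilyl)ethyl (2E,4E)-3-methyl-5-(4,4,5,5-tetramethyl-1,3,2-dioxaborolan-2-yl)hexa-2,4-dienoate (boron cis to C3)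
Conditions: Pd(PPh3)4 (5 mol%), K3PO4 (3 equiv), 1,4-dioxane/H2O, 50 °C
Reagents that add atoms: none
Why: Suzuki–Miyaura coupling of a 1,2-diborylalkene takes place selectively at the terminal, less hindered C–B bond and proceeds with retention at both olefins, forming C3–C4.

Step 11
Reactants: 18 2-(trimethylsilyl)ethyl (2E,4E)-3-methyl-5-(4,4,5,5-tetramethyl-1,3,2-dioxaborolan-2-yl)hexa-2,4-dienoate
Product: 20 2-(trimethylsilyl)ethyl (2E,4Z)-5-iodo-3-methylhexa-2,4-dienoate, via sodium methoxyboronate 19 (not isolated)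
Conditions: NaOMe, THF/MeOH, −78 °C; then ICl, CH2Cl2, −78 °C
Reagents that add atoms: iodine monochloride, ClI
Why: Iododeboronation of the pre-formed methoxy ate complex is an ipso substitution with retention (base first, then ICl), so iodine ends up cis to C3.

Step 12
Reactants: 12 2-(trimethylsilyl)ethyl (2R,3S,8S)-9-bromo-3-[(tert-butyldimethylsilyl)oxy]-2-{[(tert-butyldimethylsilyl)oxy]methyl}-8-methylnonanoate; 20 2-(trimethylsilyl)ethyl (2E,4Z)-5-iodo-3-methylhexa-2,4-dienoate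
Product: 22 bis[2-(trimethylsilyl)ethyl] (2E,4Z,7S,12S,13R)-12-[(tert-butyldimethylsilyl)oxy]-13-{[(tert-butyldimethylsilyl)oxy]methyl}-3,5,7-trimethyltetradeca-2,4-dienedioate, via alkylzinc bromide 21 (not isolated)
Conditions: 12 (1.3 equiv), Zn dust, I2 (5 mol%), DMA, 70 °C; then 20, Pd(OAc)2 (3 mol%), 2-dicyclohexylphosphino-2',6'-dimethoxybiphenyl (SPhos, 6 mol%), THF/DMA, rt to 40 °C
Reagents that add atoms: none
Why: Negishi sp3–sp2 cross-coupling: zinc inserts into the primary C–Br bond with tolerance of esters and silyl ethers, and the zerovalent palladium catalyst couples the alkylzinc with the alkenyl iodide with retention of the 4Z geometry, forming the key C5–C6 bond.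

Step 13
Reactants: 22 bis[2-(trimethylsilyl)ethyl] (2E,4Z,7S,12S,13R)-12-[(tert-butyldimethylsilyl)oxy]-13-{[(tert-butyldimethylsilyl)oxy]methyl}-3,5,7-trimethyltetradeca-2,4-dienedioate
Product: 23 bis[2-(trimethylsilyl)ethyl] (2E,4S,5R,7S,12S,13R)-12-[(tert-butyldimethylsilyl)oxy]-13-{[(tert-butyldimethylsilyl)oxy]methyl}-4,5-epoxy-3,5,7-trimethyltetradec-2-enedioate
Conditions: 1,2:4,5-di-O-isopropylidene-β-L-erythro-2,3-hexodiulo-2,6-pyranose (L-fructose-derived Shi ketone, C12H18O6, 30 mol%), Oxone (2KHSO5·KHSO4·K2SO4), K2CO3, Bu4NHSO4, MeCN/dimethoxymethane/aq. Na2B4O7–Na2EDTA buffer (pH 10.5), 0 °C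
Reagents that add atoms: potassium peroxymonosulfate (active component of Oxone), [K+].[O-]S(=O)(=O)OO
Why: Shi asymmetric epoxidation: the chiral dioxirane attacks the electron-rich trisubstituted C4=C5 bond and not the enoate C2=C3 bond, oxygen transfer is stereospecifically syn (C3 and C6 stay cis), and by the spiro transition-state model the L-fructose-derived ketone delivers oxygen to the face that gives (4S,5R), the D-fructose ketone giving the (4R,5S) sense for this substituent layout.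

Step 14
Reactants: 23 bis[2-(trimethylsilyl)ethyl] (2E,4S,5R,7S,12S,13R)-12-[(tert-butyldimethylsilyl)oxy]-13-{[(tert-butyldimethylsilyl)oxy]methyl}-4,5-epoxy-3,5,7-trimethyltetradec-2-enedioate
Product: 24 (2E,4S,5R,7S,12S,13R)-4,5-epoxy-12-hydroxy-13-(hydroxymethyl)-3,5,7-trimethyltetradec-2-enedioic acid
Conditions: TASF [(Me2N)3S+ Me3SiF2−] (8 equiv), DMF, 0 °C to rt; aq. NaH2PO4 (pH 5) work-up
Reagents that add atoms: none
Why: Fluoride-induced global deprotection: both 2-(trimethylsilyl)ethyl esters fragment (ethylene and Me3SiF) and both TBS ethers are cleaved under non-acidic conditions that the vinyl epoxide and the β-hydroxy acid tolerate.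

**Compound list**

1 | (S)-3-bromo-2-methylpropan-1-ol | BrC[C@@H](C)CO | starting material
2 | (S)-3-bromo-2-methylpropyl trifluoromethanesulfonate | BrC[C@@H](C)COS(=O)(=O)C(F)(F)F | intermediate
3 | 5-bromopent-1-ene | C=CCCCBr | starting material
4 | pent-4-en-1-ylmagnesium bromide | C=CCCC[Mg]Br | intermediate
5 | (S)-8-bromo-7-methyloct-1-ene | BrC[C@@H](C)CCCCC=C | intermediate
6 | 3-[(5S)-6-bromo-5-methylhexyl]-1,2,4-trioxolane (secondary ozonide, ring carbon unassigned) | BrC[C@@H](C)CCCCC1OCOO1 | intermediate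
7 | (S)-7-bromo-6-methylheptanal | BrC[C@@H](C)CCCCC=O | intermediate
8 | acryloyl chloride | C=CC(Cl)=O | starting material
9 | 2-(trimethylsilyl)ethyl prop-2-enoate | C=CC(=O)OCC[Si](C)(C)C | intermediate
10 | 2-(trimethylsilyl)ethyl (2R,3S,8S)-9-bromo-8-methyl-3-[(4,4,5,5-tetramethyl-1,3,2-dioxaborolan-2-yl)oxy]-2-[(4,4,5,5-tetramethyl-1,3,2-dioxaborolan-2-yl)methyl]nonanoate | BrC[C@@H](C)CCCC[C@H](OB1OC(C)(C)C(C)(C)O1)[C@@H](CB1OC(C)(C)C(C)(C)O1)C(=O)OCC[Si](C)(C)C | intermediate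
11 | 2-(trimethylsilyl)ethyl (2R,3S,8S)-9-bromo-3-hydroxy-2-(hydroxymethyl)-8-methylnonanoate | BrC[C@@H](C)CCCC[C@H](O)[C@@H](CO)C(=O)OCC[Si](C)(C)C | intermediate
12 | 2-(trimethylsilyl)ethyl (2R,3S,8S)-9-bromo-3-[(tert-butyldimethylsilyl)oxy]-2-{[(tert-butyldimethylsilyl)oxy]methyl}-8-methylnonanoate | BrC[C@@H](C)CCCC[C@H](O[Si](C)(C)C(C)(C)C)[C@@H](CO[Si](C)(C)C(C)(C)C)C(=O)OCC[Si](C)(C)C | intermediate
13 | methyl 3-oxobutanoate (methyl acetoacetate) | CC(=O)CC(=O)OC | starting material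
14 | 2-(trimethylsilyl)ethyl 3-oxobutanoate | CC(=O)CC(=O)OCC[Si](C)(C)C | intermediate
15 | 2-(trimethylsilyl)ethyl (2E)-3-{[(trifluoromethyl)sulfonyl]oxy}but-2-enoate | C/C(OS(=O)(=O)C(F)(F)F)=C\C(=O)OCC[Si](C)(C)C | intermediate
16 | propyne | CC#C | starting material
17 | (E)-1,2-bis(4,4,5,5-tetramethyl-1,3,2-dioxaborolan-2-yl)prop-1-ene (boryl groups cis) | C/C(=C/B1OC(C)(C)C(C)(C)O1)B1OC(C)(C)C(C)(C)O1 | intermediate
18 | 2-(trimethylsilyl)ethyl (2E,4E)-3-methyl-5-(4,4,5,5-tetramethyl-1,3,2-dioxaborolan-2-yl)hexa-2,4-dienoate (boron cis to C3) | O=C(OCC[Si](C)(C)C)/C=C(\C)/C=C(/C)B1OC(C)(C)C(C)(C)O1 | intermediate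
19 | sodium methoxy ate complex of boronate 18 (B-OMe borate, olefin geometry as in 18) | O=C(OCC[Si](C)(C)C)/C=C(\C)/C=C(/C)[B-]1(OC)OC(C)(C)C(C)(C)O1.[Na+] | intermediate
20 | 2-(trimethylsilyl)ethyl (2E,4Z)-5-iodo-3-methylhexa-2,4-dienoate | O=C(OCC[Si](C)(C)C)/C=C(\C)/C=C(/C)I | intermediate
21 | {(2S,7S,8R)-7-[(tert-butyldimethylsilyl)oxy]-8-{[(tert-butyldimethylsilyl)oxy]methyl}-2-methyl-9-oxo-9-[2-(trimethylsilyl)ethoxy]nonyl}zinc bromide | Br[Zn]C[C@@H](C)CCCC[C@H](O[Si](C)(C)C(C)(C)C)[C@@H](CO[Si](C)(C)C(C)(C)C)C(=O)OCC[Si](C)(C)C | intermediate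
22 | bis[2-(trimethylsilyl)ethyl] (2E,4Z,7S,12S,13R)-12-[(tert-butyldimethylsilyl)oxy]-13-{[(tert-butyldimethylsilyl)oxy]methyl}-3,5,7-trimethyltetradeca-2,4-dienedioate | O=C(OCC[Si](C)(C)C)/C=C(\C)/C=C(/C)C[C@@H](C)CCCC[C@H](O[Si](C)(C)C(C)(C)C)[C@@H](CO[Si](C)(C)C(C)(C)C)C(=O)OCC[Si](C)(C)C | intermediate
23 | bis[2-(trimethylsilyl)ethyl] (2E,4S,5R,7S,12S,13R)-12-[(tert-butyldimethylsilyl)oxy]-13-{[(tert-butyldimethylsilyl)oxy]methyl}-4,5-epoxy-3,5,7-trimethyltetradec-2-enedioate | C/C(=C\C(=O)OCC[Si](C)(C)C)[C@@H]1O[C@]1(C)C[C@@H](C)CCCC[C@H](O[Si](C)(C)C(C)(C)C)[C@@H](CO[Si](C)(C)C(C)(C)C)C(=O)OCC[Si](C)(C)C | intermediate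
24 | (2E,4S,5R,7S,12S,13R)-4,5-epoxy-12-hydroxy-13-(hydroxymethyl)-3,5,7-trimethyltetradec-2-enedioic acid | C/C(=C\C(=O)O)[C@@H]1O[C@]1(C)C[C@@H](C)CCCC[C@H](O)[C@@H](CO)C(=O)O | target

**Totals**

Total step count: 14.
Longest linear sequence: 8 steps (1, 2, 3, 5, 6, 12, 13, 14). The west branch is 7, 8, 10, 11 and then 12–14; steps 4 and 9 are one-step side branches.

**Steps most likely to fail, with fallbacks**

Step 5 (the proposed new method).
- Risks: copper boryl may add directly to the aldehyde (1,2-diboration); the primary C–Br bond may be borylated; syn/anti and enantio-control are unproven for an unbranched aliphatic aldehyde; the sense of induction of the ligand is not known, so the ligand antipode is fixed by a pilot run to give the (2R,3S) series.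
- Fallback (known chemistry, Evans crotonate-imide aldol): sets out from 7 and comes back at 12. (R)-4-Benzyl-1,3-oxazolidin-2-one is N-acylated (n-BuLi, (E)-but-2-enoyl chloride, THF, −78 °C) to (4R)-4-benzyl-3-[(2E)-but-2-enoyl]-1,3-oxazolidin-2-one F1. Its dibutylboron dienolate (Bu2BOTf, Et3N, CH2Cl2, −78 °C) adds to 7 at the α-carbon to give the syn adduct (4R)-4-benzyl-3-[(2R,3S,8S)-9-bromo-2-ethenyl-3-hydroxy-8-methylnonanoyl]-1,3-oxazolidin-2-one F2. TBSOTf/2,6-lutidine gives (4R)-4-benzyl-3-[(2R,3S,8S)-9-bromo-3-[(tert-butyldimethylsilyl)oxy]-2-ethenyl-8-methylnonanoyl]-1,3-oxazolidin-2-one F3. Ozonolysis of the vinyl group with borohydride work-up (O3, CH2Cl2/MeOH, −78 °C; NaBH4, −78 to −20 °C) gives (4R)-4-benzyl-3-[(2R,3S,8S)-9-bromo-3-[(tert-butyldimethylsilyl)oxy]-2-(hydroxymethyl)-8-methylnonanoyl]-1,3-oxazolidin-2-one F4. TBSCl/imidazole (DMF) gives (4R)-4-benzyl-3-[(2R,3S,8S)-9-bromo-3-[(tert-butyldimethylsilyl)oxy]-2-{[(tert-butyldimethylsilyl)oxy]methyl}-8-methylnonanoyl]-1,3-oxazolidin-2-one F5. LiOCH2CH2SiMe3 (from Me3SiCH2CH2OH and n-BuLi, THF, 0 °C) exchanges the auxiliary for the 2-(trimethylsilyl)ethyl ester, which is 12.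

Step 13.
- Risks: face selectivity and ee are untested for a Z-trisubstituted olefin in a twisted 3-methyl-dienoate; the facial assignment rests on the spiro model; the diastereomer would be hard to separate.
- Fallback (hydroxyl-directed Sharpless epoxidation on a nerol-type alcohol, then late construction of the enoate): sets out from 12 and comes back at 23. But-2-yn-1-ol is converted (NaAlH2(OCH2CH2OMe)2, THF, 0 °C; then I2, −78 °C) into (2Z)-3-iodobut-2-en-1-ol F6 and silylated (Et3SiCl, imidazole) to triethyl{[(2Z)-3-iodobut-2-en-1-yl]oxy}silane F7. The zinc reagent 21 (from 12 as in step 12) is coupled with F7 (Pd(OAc)2, SPhos) to give 2-(trimethylsilyl)ethyl (2R,3S,8S,10Z)-3-[(tert-butyldimethylsilyl)oxy]-2-{[(tert-butyldimethylsilyl)oxy]methyl}-8,10-dimethyl-12-[(triethylsilyl)oxy]dodec-10-enoate F8. Pyridinium p-toluenesulfonate in MeOH (0 °C) removes only the triethylsilyl group to give the (10Z)-12-hydroxy compound F9. Sharpless epoxidation (Ti(Oi-Pr)4, L-(+)-diethyl tartrate, t-BuOOH, 4 Å sieves, CH2Cl2, −20 °C; the sense that gives (2S,3R)-epoxynerol from nerol) gives 2-(trimethylsilyl)ethyl (2R,3S,8S)-3-[(tert-butyldimethylsilyl)oxy]-2-{[(tert-butyldimethylsilyl)oxy]methyl}-9-[(2R,3S)-3-(hydroxymethyl)-2-methyloxiran-2-yl]-8-methylnonanoate F10. Dess–Martin oxidation gives the corresponding epoxy aldehyde (CHO at C3, oxirane as in 23) F11. MeMgBr (THF, −78 °C) gives the C3 secondary alcohol (both epimers, oxirane as in 23) F12. A second Dess–Martin oxidation gives the epoxy methyl ketone (acetyl group on C4, oxirane as in 23) F13. Horner–Wadsworth–Emmons olefination with 2-(trimethylsilyl)ethyl (diethoxyphosphoryl)acetate/NaH (THF, 0 °C to rt), with removal of the minor 2Z isomer, gives 23.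

Step 11.
- Risks: the stereochemical fidelity of iododeboronation on an α-methyl dienyl boronate (competing ICl addition to the diene gives the inverted iodide) and brief exposure of the ester to methoxide.
- Fallback (the roles of the coupling partners are reversed and no iodide is made): sets out from 18 (with 12) and comes back at 22. The alkenyl boronate 18 is coupled directly with the primary alkyl bromide 12 in an sp2–sp3 Suzuki–Miyaura reaction of the alkyl-bromide type (Pd(OAc)2, P(t-Bu)2Me·HBF4, K3PO4·H2O, tert-amyl alcohol, rt to 40 °C), which keeps both olefin geometries; the new compounds on this way: none F0.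

**Further compounds**

F1 | step 5 | (4R)-4-benzyl-3-[(2E)-but-2-enoyl]-1,3-oxazolidin-2-one | C/C=C/C(=O)N1C(=O)OC[C@H]1Cc1ccccc1
F2 | step 5 | (4R)-4-benzyl-3-[(2R,3S,8S)-9-bromo-2-ethenyl-3-hydroxy-8-methylnonanoyl]-1,3-oxazolidin-2-one | BrC[C@@H](C)CCCC[C@H](O)[C@@H](C=C)C(=O)N1C(=O)OC[C@H]1Cc1ccccc1
F3 | step 5 | (4R)-4-benzyl-3-[(2R,3S,8S)-9-bromo-3-[(tert-butyldimethylsilyl)oxy]-2-ethenyl-8-methylnonanoyl]-1,3-oxazolidin-2-one | BrC[C@@H](C)CCCC[C@H](O[Si](C)(C)C(C)(C)C)[C@@H](C=C)C(=O)N1C(=O)OC[C@H]1Cc1ccccc1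
F4 | step 5 | (4R)-4-benzyl-3-[(2R,3S,8S)-9-bromo-3-[(tert-butyldimethylsilyl)oxy]-2-(hydroxymethyl)-8-methylnonanoyl]-1,3-oxazolidin-2-one | BrC[C@@H](C)CCCC[C@H](O[Si](C)(C)C(C)(C)C)[C@@H](CO)C(=O)N1C(=O)OC[C@H]1Cc1ccccc1
F5 | step 5 | (4R)-4-benzyl-3-[(2R,3S,8S)-9-bromo-3-[(tert-butyldimethylsilyl)oxy]-2-{[(tert-butyldimethylsilyl)oxy]methyl}-8-methylnonanoyl]-1,3-oxazolidin-2-one | BrC[C@@H](C)CCCC[C@H](O[Si](C)(C)C(C)(C)C)[C@@H](CO[Si](C)(C)C(C)(C)C)C(=O)N1C(=O)OC[C@H]1Cc1ccccc1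
F0 | step 11 | none | none
F6 | step 13 | (2Z)-3-iodobut-2-en-1-ol | C/C(I)=C/CO
F7 | step 13 | triethyl{[(2Z)-3-iodobut-2-en-1-yl]oxy}silane | C/C(I)=C/CO[Si](CC)(CC)CC
F8 | step 13 | 2-(trimethylsilyl)ethyl (2R,3S,8S,10Z)-3-[(tert-butyldimethylsilyl)oxy]-2-{[(tert-butyldimethylsilyl)oxy]methyl}-8,10-dimethyl-12-[(triethylsilyl)oxy]dodec-10-enoate | CC[Si](CC)(CC)OC/C=C(/C)C[C@@H](C)CCCC[C@H](O[Si](C)(C)C(C)(C)C)[C@@H](CO[Si](C)(C)C(C)(C)C)C(=O)OCC[Si](C)(C)C
F9 | step 13 | 2-(trimethylsilyl)ethyl (2R,3S,8S,10Z)-3-[(tert-butyldimethylsilyl)oxy]-2-{[(tert-butyldimethylsilyl)oxy]methyl}-12-hydroxy-8,10-dimethyldodec-10-enoate | OC/C=C(/C)C[C@@H](C)CCCC[C@H](O[Si](C)(C)C(C)(C)C)[C@@H](CO[Si](C)(C)C(C)(C)C)C(=O)OCC[Si](C)(C)C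
F10 | step 13 | 2-(trimethylsilyl)ethyl (2R,3S,8S)-3-[(tert-butyldimethylsilyl)oxy]-2-{[(tert-butyldimethylsilyl)oxy]methyl}-9-[(2R,3S)-3-(hydroxymethyl)-2-methyloxiran-2-yl]-8-methylnonanoate | OC[C@@H]1O[C@]1(C)C[C@@H](C)CCCC[C@H](O[Si](C)(C)C(C)(C)C)[C@@H](CO[Si](C)(C)C(C)(C)C)C(=O)OCC[Si](C)(C)C
F11 | step 13 | epoxy aldehyde from F10 (CHO in place of CH2OH, oxirane configured as in 23) | O=C[C@@H]1O[C@]1(C)C[C@@H](C)CCCC[C@H](O[Si](C)(C)C(C)(C)C)[C@@H](CO[Si](C)(C)C(C)(C)C)C(=O)OCC[Si](C)(C)C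
F12 | step 13 | secondary alcohol from F11 and MeMgBr (1-hydroxyethyl on the oxirane, both carbinol epimers, oxirane as in 23) | CC(O)[C@@H]1O[C@]1(C)C[C@@H](C)CCCC[C@H](O[Si](C)(C)C(C)(C)C)[C@@H](CO[Si](C)(C)C(C)(C)C)C(=O)OCC[Si](C)(C)C
F13 | step 13 | epoxy methyl ketone from F12 (acetyl on the oxirane, oxirane as in 23) | CC(=O)[C@@H]1O[C@]1(C)C[C@@H](C)CCCC[C@H](O[Si](C)(C)C(C)(C)C)[C@@H](CO[Si](C)(C)C(C)(C)C)C(=O)OCC[Si](C)(C)C
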